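## Structural features

The target is a furanoheliangolide. Germacrane locants are used throughout: C1 is the ring ketone, C2=C3 and C4=C5 are the ring alkenes, and C6 to C10 complete the ten-membered carbocycle. C11, C12 and C13 form the methylene-lactone unit, C14 is the methyl on C10, and C15 is the CH2OH on C4. One oxygen bridges C3 and C10. The atoms O, C3, C2, C1, C10 therefore form a 3(2H)-furanone, and O with C3 to C10 forms a nine-membered oxacycle (an 11-oxabicyclo[6.2.1]undecane with a bridgehead alkene).

A trans α-methylene-γ-butyrolactone (O6–C12) is fused at C6–C7, and C8 carries the (R)-2-methylbutanoate. C6, C7 and C8 are contiguous stereocentres (6R,7R,8R; H6/H7 trans, H7/H8 cis). The quaternary C10 (S) is separated from them by C9H2 and is 1,3-related to C8. C4=C5 is trisubstituted, cis within the ring, and conjugated with the furanone.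

The fragile groups are the exocyclic Michael acceptor C11=C13, the cross-conjugated dienone, the allylic O6–C6 bond and the free allylic C15–OH. The real difficulty is closing the strained nine- or ten-membered bridged ring with the correct alkene geometry, while relating C10 to the C6–C8 triad.

The key step exploits one feature. O8 and O10 are 1,3-related through C9, and C10 carries C1(=O)–C2. Once C2–C3 and O10–C3 are cut, C3 is simply an acyl carbon. It can be parked on O8 as a seven-membered lactone and then handed to O10 and C2 through six- and five-membered transition states.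

## Logic of the disconnections

**27 to 26 to 24 + 25.** The O15–Si bond and the O8–acyl bond are cut. Both are last-stage events, because 24 has only one free hydroxyl, the one on C8. This removes the side-chain stereocentre, which comes from 25. The forward demand is mild acylation and fluoride deprotection that leave the methylene lactone and the dienone untouched.

**24 to 21 (key).** C2–C3 and O10–C3 are cut, and C3 is reconnected to O8. The bridged bicycle (furanone, nine-membered oxacycle and ten-membered carbocycle) becomes a seven-membered unsaturated lactone carrying an open α-ketol side chain. Both bridges disappear in one operation and no stereocentre changes. The forward step must move the acyl carbon O8 to O10 to C2 and finish with loss of water. It must also select C3 over C12, C13 and C5.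

**21 to 20.** C4=C5 is cut. Inside a seven-membered ring this alkene can only be cis, so the geometry problem of the target disappears. Ring closure becomes a common-ring metathesis instead of a nine-membered one. The demand is that a 1,1-disubstituted acrylate couples with a propenyl group.

**20 to 19 + 18.** The O8–C3 ester bond is cut, with inversion at C8. The tether oxygen is the same oxygen that later carries the natural ester, so the tether costs no extra atoms. The demand is an SN2-type esterification at a hindered secondary carbinol.

**19 to 8 + 15.** C7–C8 is cut. This separates the C10 fragment from the C6 fragment, each with a single stereocentre. C7, C8 and the exocyclic methylene arise together. The demand is γ-selective (SE2') allylation anti to the C6 substituent through a closed transition state.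

**15 to 14 to 12 + 13; 12 to 11 to 9 + 10.** C7=C11 (five-ring metathesis) and the O6–C12 ester bond are cut. C6 comes from a kinetic resolution of a simple dienol. The demand is that the catalyst engages the vinyl group and not the propenyl group.

**8 to 7 to 5 + 6; 5 to 3 + 4; 3 to 1 + 2.** The bonds cut are the C8=CH2 bond of the allyl group of 7, C1–C2, C9–C10 and the acetal. C10 is created by alkylation of a chiral-pool enolate whose original stereocentre is stored in an acetal carbon.

**18 to 17 to 16.** These are protecting-group and ester operations on the three-carbon C3/C4/C15 unit.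

## Other disconnections considered

**Alternative 1:** This is the first idea that comes to mind. Cut C6–C7 and O6–C12. The forward key step is an intramolecular Barbier or Nozaki–Hiyama–Kishi allylation with lactonisation of the ω-formyl allylic bromide A1 on a preformed furanone. That step closes the nine-membered ring end to end and sets C6 and C7 under macrocyclic control that is hard to predict from a model. It also needs a Z-configured γ-oxo dienone aldehyde, which is prone to Z/E isomerisation, and a long linear build-up of A1. The chosen plan closes only 5-, 6- and 7-membered arrays and fixes C6 and C7 before any medium ring exists.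

**Alternative 2:** Cut C4=C5 directly. The forward key step is ring-closing metathesis of diene A2, with the furanone already in place, to the nine-membered ring. The reacting alkene on the furanone is 1,1-disubstituted, conjugated and electron-poor, and the product is a strained trisubstituted alkene. Oligomerisation and ring-opening of the product should therefore compete, and the geometry is not enforced as strictly as in a seven-membered ring. The chosen plan makes the same bond in a seven-membered lactone and expands afterwards.

**Alternative 3:** Cut C9–C10 and reconnect the bridge oxygen to C7. The forward key step is metal-carbenoid formation from the diazoketone A3 (a 2,6-cis-dihydropyran), oxonium ylide formation and [2,3]-shift to the oxabicyclo[6.2.1] ketone A4. This fits the bridged skeleton well. However, it places an alkene at C7=C8, exactly where the target needs a C–C and a C–O bond. The methyl-bearing carbenoid also has a competing 1,2-hydride shift, and the tetrahydrofuranone must still be dehydrogenated. The steps needed after the key step outweigh the gain.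

Key step: step 14

Assumption: locants C1–C15 and O6, O8, O10 are those defined under "Structural features". Compounds 1, 2, 4, 6, 9, 10, 13, 16 and 25 are taken as commercially available.

## Route

Step 1
Reactants: 1 (R)-lactic acid; 2 pivalaldehyde
Product: 3 (2R,5R)-2-tert-butyl-5-methyl-1,3-dioxolan-4-one (cis)
Conditions: p-TsOH (cat.), H2SO4 (cat.), pentane, reflux, Dean–Stark; recrystallisation
Reagents that add atoms: none
Why: Acid-catalysed acetalisation (self-regeneration of stereocentres). The cis acetal is the thermodynamically preferred and crystalline isomer, so the lactic stereocentre sets the new acetal carbon.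

Step 2
Reactants: 3; 4 allyl bromide
Product: 5 (2R,5S)-2-tert-butyl-5-methyl-5-(prop-2-enyl)-1,3-dioxolan-4-one
Conditions: LDA (commercial solution), THF, −78 °C; then 4, −78 → −30 °C
Reagents that add atoms: none
Why: Enolate alkylation. The planar lithium enolate is attacked anti to the tert-butyl group, which rebuilds the centre (future C10, S) as a quaternary carbon bearing C9 and C14.

Step 3
Reactants: 5; 6 methyllithium
Product: 7 (3S)-3-hydroxy-3-methylhex-5-en-2-one
Conditions: THF, −78 °C; then H2O
Reagents that add atoms: none
Why: 1,2-Addition to the lactone-type carbonyl. There is no α-hydrogen, so enolisation cannot compete, and the lithium hemiketal resists a second addition. On work-up it collapses with loss of the acetal aldehyde; C10 is not touched.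

Step 4
Reactants: 7
Product: 8 (3S)-3-hydroxy-3-methyl-4-oxopentanal
Conditions: O3, CH2Cl2, −78 °C; Me2S, −78 °C → rt; used crude
Reagents that add atoms: ozone, [O-][O+]=O
Why: Ozonolysis with reductive work-up of the only alkene. The neutral conditions avoid retro-aldol cleavage and dehydration of the β-hydroxy aldehyde.

Step 5
Reactants: 9 (E)-but-2-enal; 10 vinylmagnesium bromide
Product: 11 rac-(4E)-hexa-1,4-dien-3-ol
Conditions: THF, −78 → 0 °C; then H2O
Reagents that add atoms: none
Why: 1,2-Addition of a Grignard reagent to an enal. The E geometry of the propenyl group is retained.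

Step 6
Reactants: 11
Product: 12 (3S,4E)-hexa-1,4-dien-3-ol
Conditions: Ti(OiPr)4 (cat.), D-(−)-DIPT (cat.), t-BuOOH (0.6 equiv), 4 Å MS, CH2Cl2, −20 °C, stopped past half conversion
Reagents that add atoms: none
Why: Sharpless kinetic resolution. With D-(−)-tartrate the (R)-alcohol is epoxidised quickly at its E-disubstituted alkene and the (S)-alcohol is left behind. The monosubstituted vinyl group reacts far more slowly. This sets C6.

Step 7
Reactants: 12; 13 2-(bromomethyl)acrylic acid
Product: 14 (3S,4E)-hexa-1,4-dien-3-yl 2-(bromomethyl)prop-2-enoate
Conditions: DCC, DMAP (low loading), CH2Cl2, 0 °C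
Reagents that add atoms: none
Why: Steglich esterification. The carbinol C–O bond is not broken, so C6 keeps its configuration. Little DMAP is used, to limit its reaction with the allylic bromide.

Step 8
Reactants: 14
Product: 15 (5R)-3-(bromomethyl)-5-[(1E)-prop-1-enyl]furan-2(5H)-one
Conditions: Grubbs II (cat.), CH2Cl2, reflux, dilute
Reagents that add atoms: none
Why: Ring-closing metathesis to a butenolide. The catalyst loads on the monosubstituted vinyl group and closes onto the acrylate, so the slower propenyl group stays on C6. The neutral medium protects the acidic doubly allylic H6.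

Step 9
Reactants: 16 methyl 2-(hydroxymethyl)acrylate
Product: 17 methyl 2-{[(tert-butyldimethylsilyl)oxy]methyl}acrylate
Conditions: TBSCl, imidazole, CH2Cl2, 0 °C → rt
Reagents that add atoms: tert-butyldimethylsilyl chloride, CC(C)(C)[Si](C)(C)Cl
Why: Standard silylation of a primary allylic alcohol. The group masks O15 until the last step.

Step 10
Reactants: 17
Product: 18 2-{[(tert-butyldimethylsilyl)oxy]methyl}acrylic acid
Conditions: LiOH, THF/H2O, 0 °C → rt; then 1 M HCl to pH 4
Reagents that add atoms: lithium hydroxide, [Li+].[OH-]
Why: Saponification of a methyl ester. A primary TBS ether tolerates cold aqueous LiOH and the brief mild acidification.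

Step 11
Reactants: 8; 15
Product: 19 (4R,5R)-4-[(1S,3S)-1,3-dihydroxy-3-methyl-4-oxopentyl]-3-methylidene-5-[(1E)-prop-1-enyl]oxolan-2-one (the 8-epi alcohol; C8 = S)
Conditions: In powder, THF/H2O, rt
Reagents that add atoms: none
Why: Barbier-type indium allylation with an α-(bromomethyl)butenolide, reacting at C7 (SE2') and unveiling C11=C13. C7 is set by attack anti to the C6 propenyl group (trans lactone). The ring locks the allylmetal in an E-crotyl-type geometry, so a Zimmerman–Traxler chair should give the anti (8S) carbinol. The aldehyde reacts in preference to the hindered ketone.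

Step 12
Reactants: 19; 18
Product: 20 the (8R) ester: the 2-{[(tert-butyldimethylsilyl)oxy]methyl}acrylate of the C8-inverted alcohol; lactone, 10-OH and methyl ketone unchanged
Conditions: PPh3, DIAD, toluene, 0 °C → rt
Reagents that add atoms: none
Why: Mitsunobu esterification. SN2 displacement inverts C8 to the natural R configuration and installs the C3/C4/C15 unit on O8 in the same operation. The tertiary 10-OH is not activated.

Step 13
Reactants: 20
Product: 21 the seven-membered O8–C3 lactone (2,7-dihydrooxepin-2-one) with Z-C4=C5 and C4–CH2OTBS, trans-fused at C6–C7 to the α-methylene-γ-butyrolactone; C8 bears the (2S)-2-hydroxy-2-methyl-3-oxobutyl chain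
Conditions: Hoveyda–Grubbs II (cat.), 1,4-benzoquinone (cat.), toluene, 80 °C, high dilution
Reagents that add atoms: none
Why: Ring-closing metathesis to a common-size ring. The seven-membered ring allows only the cis alkene needed in the target. The C11=C13 methylene is a poor partner and could only give a four-membered ring or a tetrasubstituted alkene.

Step 14
Reactants: 21
Product: 24 8-hydroxy furanone (8-O-desacyl-15-O-TBS target), via nine-membered C10–O lactone 22 (not isolated), via ten-membered 10-hydroxy-1,3-diketone 23 (not isolated)
Conditions: LiHMDS (3.2 equiv), THF, high dilution, −78 → −10 °C; AcOH; then PPTS (cat.), 4 Å MS, CH2Cl2, rt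
Reagents that add atoms: none
Why: Proposed new method: LiHMDS forms the C10 alkoxide and the C2 enolate of the methyl ketone (C10 is quaternary, so C2 is the only enolisable position of that ketone). O10 then adds to the lactone carbonyl C3 through a chair-like six-membered array (6-exo-trig, O10–C10–C9–C8–O8–C3), and collapse with loss of O8 turns the seven-membered lactone into the nine-membered lactone 22 by ring expansion, not by end-to-end closure. In 22 the C2 enolate is 1,5 to C3 and closes the furanone ring by a 5-exo-trig Claisen (Dieckmann-type) attack, and direct attack of C2 on C3 of 21 (seven-membered array) feeds the same manifold. Deprotonation to the diketonate of 23 is the thermodynamic sink that pays for the ring strain and makes the uphill translactonisation productive, and mild acid then dehydrates the hydroxy-diketone/hemiketal to the vinylogous ester 24. The closest known reaction types are the Baker–Venkataraman O-to-C acyl shift, the base-induced condensation of α-acyloxy ketones to 3(2H)-furanones and translactonisation ring expansions, none of which has been shown for a lactone-to-bridged-furanone expansion. No stereocentre is formed and only acyl–oxygen bonds are broken, so 6R,7R,8R,10S and the Z geometry fixed in step 13 carry over. The selectivity needed is C3 over C12, C13 and C5: only C3 is reachable by O10 and C2 through six- and five-membered arrays, whereas the others need seven- or eight-membered ones, and high dilution suppresses intermolecular condensation.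

Step 15
Reactants: 24; 25 (R)-2-methylbutanoic acid
Product: 26 15-O-TBS ether of the target
Conditions: DCC, DMAP, CH2Cl2, 0 °C → rt
Reagents that add atoms: none
Why: Steglich esterification of the only free hydroxyl. The C8–O bond is untouched, and carbodiimide activation avoids a ketene pathway, so the α-stereocentre of 25 is kept.

Step 16
Reactants: 26
Product: 27 target (CNP0307052.2)
Conditions: HF·pyridine, pyridine/THF, 0 °C
Reagents that add atoms: none
Why: Buffered fluoride cleavage of a primary allylic TBS ether. The conditions are neither basic nor nucleophilic enough to affect the methylene lactone, the ester or the furanone.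

## Compound list

1 | (R)-lactic acid | C[C@@H](O)C(=O)O | starting material
2 | pivalaldehyde | CC(C)(C)C=O | starting material
3 | (2R,5R)-2-tert-butyl-5-methyl-1,3-dioxolan-4-one | C[C@H]1O[C@@H](C(C)(C)C)OC1=O | intermediate
4 | allyl bromide | C=CCBr | starting material
5 | (2R,5S)-2-tert-butyl-5-methyl-5-(prop-2-enyl)-1,3-dioxolan-4-one | C=CC[C@]1(C)O[C@@H](C(C)(C)C)OC1=O | intermediate
6 | methyllithium | [Li]C | starting material
7 | (3S)-3-hydroxy-3-methylhex-5-en-2-one | C=CC[C@](C)(O)C(C)=O | intermediate
8 | (3S)-3-hydroxy-3-methyl-4-oxopentanal | O=CC[C@](C)(O)C(C)=O | intermediate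
9 | (E)-but-2-enal | C/C=C/C=O | starting material
10 | vinylmagnesium bromide | C=C[Mg]Br | starting material
11 | rac-(4E)-hexa-1,4-dien-3-ol | C=CC(O)/C=C/C | intermediate
12 | (3S,4E)-hexa-1,4-dien-3-ol | C=C[C@H](O)/C=C/C | intermediate
13 | 2-(bromomethyl)acrylic acid | C=C(CBr)C(=O)O | starting material
14 | (3S,4E)-hexa-1,4-dien-3-yl 2-(bromomethyl)prop-2-enoate | C=C[C@H](OC(=O)C(=C)CBr)/C=C/C | intermediate
15 | (5R)-3-(bromomethyl)-5-[(1E)-prop-1-enyl]furan-2(5H)-one | C/C=C/[C@H]1OC(=O)C(CBr)=C1 | intermediate
16 | methyl 2-(hydroxymethyl)acrylate | C=C(CO)C(=O)OC | starting material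
17 | methyl 2-{[(tert-butyldimethylsilyl)oxy]methyl}acrylate | C=C(CO[Si](C)(C)C(C)(C)C)C(=O)OC | intermediate
18 | 2-{[(tert-butyldimethylsilyl)oxy]methyl}acrylic acid | C=C(CO[Si](C)(C)C(C)(C)C)C(=O)O | intermediate
19 | 8-epi alcohol, (4R,5R)-4-[(1S,3S)-1,3-dihydroxy-3-methyl-4-oxopentyl]-3-methylidene-5-[(1E)-prop-1-enyl]oxolan-2-one | C=C1C(=O)O[C@H](/C=C/C)[C@H]1[C@@H](O)C[C@](C)(O)C(C)=O | intermediate
20 | (8R) 2-(TBSO-methyl)acrylate ester | C=C1C(=O)O[C@H](/C=C/C)[C@H]1[C@H](OC(=O)C(=C)CO[Si](C)(C)C(C)(C)C)C[C@](C)(O)C(C)=O | intermediate
21 | seven-membered O8–C3 lactone fused to the methylene lactone | C=C1C(=O)O[C@@H]2/C=C(/CO[Si](C)(C)C(C)(C)C)C(=O)O[C@H](C[C@](C)(O)C(C)=O)[C@@H]12 | intermediate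
22 | nine-membered O10–C3 lactone (10-acetyl, 8-OH free) | C=C1C(=O)O[C@@H]2/C=C(/CO[Si](C)(C)C(C)(C)C)C(=O)O[C@](C)(C(C)=O)C[C@@H](O)[C@@H]12 | intermediate
23 | ten-membered 8,10-dihydroxy-1,3-diketone | C=C1C(=O)O[C@@H]2/C=C(/CO[Si](C)(C)C(C)(C)C)C(=O)CC(=O)[C@@](C)(O)C[C@@H](O)[C@@H]12 | intermediate
24 | 8-hydroxy furanone (8-O-desacyl-15-O-TBS target) | C=C1C(=O)O[C@@H]2/C=C(/CO[Si](C)(C)C(C)(C)C)C3=CC(=O)[C@](C)(C[C@@H](O)[C@@H]12)O3 | intermediate
25 | (R)-2-methylbutanoic acid | CC[C@@H](C)C(=O)O | starting material
26 | 15-O-TBS ether of the target | C=C1C(=O)O[C@@H]2/C=C(/CO[Si](C)(C)C(C)(C)C)C3=CC(=O)[C@](C)(C[C@@H](OC(=O)[C@H](C)CC)[C@@H]12)O3 | intermediate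
27 | target CNP0307052.2 | C=C1C(=O)O[C@@H]2/C=C(/CO)C3=CC(=O)[C@](C)(C[C@@H](OC(=O)[C@H](C)CC)[C@@H]12)O3 | target

## Step count and least certain steps

The route has 16 steps in total. The longest linear sequence is 10 steps (steps 1–4 and 11–16).

**Step 14 (key, proposed new method).**
- **What may go wrong:** The tetrahedral intermediate may simply revert, because the seven-membered lactone is favoured over the nine-membered one. Slower processes could then take over. These include intermolecular Claisen or aldol condensation, conjugate addition of alkoxide or enolate to C13, and, after release of O8, migration of the C12 acyl group from O6 to O8.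
- **Fallback (known reaction types only):** This sets out from 7. The tertiary hydroxyl of 7 is acylated with 18 (mixed anhydride, DMAP) to give the α-acyloxy ketone F1. The established base-then-acid condensation of α-acyloxy ketones converts F1 to the monocyclic furanone F2. Catalytic dihydroxylation with periodate cleavage of the isolated allyl double bond gives aldehyde F3. Indium coupling with 15 gives the 8-epi alcohol F4, and Mitsunobu esterification with 25 gives the diene F5. Direct ring-closing metathesis of the nine-membered ring then comes back to the route at 26.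

**Step 12 (Mitsunobu inversion).**
- **What may go wrong:** Activation of the hindered carbinol may be slow. Elimination towards the allylic H7 is possible, the substrate may be drained into its cyclic C1 hemiketal, and free phosphine may add to the acrylate units.
- **Fallback:** This sets out from 19. It is acylated with 18 with retention (DCC, DMAP) to give the 8-epi ester F6. F6 is closed by metathesis to the 8-epi lactone F7 and taken through the acyl walk to the 8-epi alcohol F8. C8 is corrected only then, by Dess–Martin oxidation to ketone F9 and Luche-type reduction from the exposed outer face of the medium ring. The furanone carbonyl is a deactivated vinylogous ester at that stage. This comes back to the route at 24.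

**Step 11 (indium allylation).**
- **What may go wrong:** Discrimination between chair and boat arrangements may be weak, giving poor control at C8. The metal alkoxide may translactonise onto C12, and the labile aldehyde 8 may undergo retro-aldol loss.
- **Fallback:** This sets out from 12 and replaces the closed transition state by an open one. 2-[(Trimethylsilyl)methyl]acrylic acid F10, obtained from its commercial ethyl ester by saponification, is esterified with 12 to give F11. Metathesis gives the allylsilane butenolide F12. A Hosomi–Sakurai reaction with 8 (BF3·OEt2, −78 °C, syn-selective open transition state) should give the natural (8R) alcohol F13 directly. Acylation of F13 with 18 with retention comes back to the route at 20 and makes the inversion unnecessary.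

**Step 13 (seven-ring metathesis).**
- **What may go wrong:** Closure may be slow, because a bulky, electron-poor 1,1-disubstituted alkene must meet an allylically oxygenated propenyl group. Oligomerisation and alkene migration could then compete.
- **Fallback:** This sets out from 19 and removes the bulk by carrying C15 as a methyl group and oxidising it last. Mitsunobu esterification with methacrylic acid gives F14, and metathesis gives the lactone F15. The acyl walk gives the 15-deoxy alcohol F16, and esterification with 25 gives the 15-deoxy ester F17. Allylic oxidation (SeO2, t-BuOOH) at the only methyl group on the more substituted alkene terminus then comes back to the route at 27.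

## Further compounds

F1 | step 14 | (3S)-3-methyl-2-oxohex-5-en-3-yl 2-{[(tert-butyldimethylsilyl)oxy]methyl}acrylate | C=CC[C@](C)(OC(=O)C(=C)CO[Si](C)(C)C(C)(C)C)C(C)=O
F2 | step 14 | (2S)-2-allyl-2-methyl-5-[3-(TBSO)prop-1-en-2-yl]furan-3(2H)-one | C=CC[C@]1(C)OC(C(=C)CO[Si](C)(C)C(C)(C)C)=CC1=O
F3 | step 14 | 2-{(2S)-2-methyl-3-oxo-5-[3-(TBSO)prop-1-en-2-yl]-2,3-dihydrofuran-2-yl}acetaldehyde | O=CC[C@]1(C)OC(C(=C)CO[Si](C)(C)C(C)(C)C)=CC1=O
F4 | step 14 | 8-epi alcohol carrying the preformed furanone | C=C1C(=O)O[C@H](/C=C/C)[C@H]1[C@@H](O)C[C@]1(C)OC(C(=C)CO[Si](C)(C)C(C)(C)C)=CC1=O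
F5 | step 14 | (8R) (R)-2-methylbutanoate diene for nine-ring metathesis | C=C1C(=O)O[C@H](/C=C/C)[C@H]1[C@H](OC(=O)[C@H](C)CC)C[C@]1(C)OC(C(=C)CO[Si](C)(C)C(C)(C)C)=CC1=O
F6 | step 12 | 8-epi ester (8S epimer of 20) | C=C1C(=O)O[C@H](/C=C/C)[C@H]1[C@@H](OC(=O)C(=C)CO[Si](C)(C)C(C)(C)C)C[C@](C)(O)C(C)=O
F7 | step 12 | 8-epi seven-membered lactone | C=C1C(=O)O[C@@H]2/C=C(/CO[Si](C)(C)C(C)(C)C)C(=O)O[C@@H](C[C@](C)(O)C(C)=O)[C@@H]12
F8 | step 12 | 8-epi hydroxy furanone | C=C1C(=O)O[C@@H]2/C=C(/CO[Si](C)(C)C(C)(C)C)C3=CC(=O)[C@](C)(C[C@H](O)[C@@H]12)O3
F9 | step 12 | 8-oxo furanone | C=C1C(=O)O[C@@H]2/C=C(/CO[Si](C)(C)C(C)(C)C)C3=CC(=O)[C@](C)(CC(=O)[C@@H]12)O3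
F10 | step 11 | 2-[(trimethylsilyl)methyl]acrylic acid | C=C(C[Si](C)(C)C)C(=O)O
F11 | step 11 | (3S,4E)-hexa-1,4-dien-3-yl 2-[(trimethylsilyl)methyl]acrylate | C=C[C@H](OC(=O)C(=C)C[Si](C)(C)C)/C=C/C
F12 | step 11 | (5R)-5-[(1E)-prop-1-enyl]-3-[(trimethylsilyl)methyl]furan-2(5H)-one | C/C=C/[C@H]1OC(=O)C(C[Si](C)(C)C)=C1
F13 | step 11 | natural (8R) alcohol (C8 epimer of 19) | C=C1C(=O)O[C@H](/C=C/C)[C@H]1[C@H](O)C[C@](C)(O)C(C)=O
F14 | step 13 | (8R) methacrylate ester | C=C1C(=O)O[C@H](/C=C/C)[C@H]1[C@H](OC(=O)C(C)=C)C[C@](C)(O)C(C)=O
F15 | step 13 | 15-deoxy seven-membered lactone | C=C1C(=O)O[C@@H]2/C=C(/C)C(=O)O[C@H](C[C@](C)(O)C(C)=O)[C@@H]12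
F16 | step 13 | 15-deoxy 8-hydroxy furanone | C=C1C(=O)O[C@@H]2/C=C(/C)C3=CC(=O)[C@](C)(C[C@@H](O)[C@@H]12)O3
F17 | step 13 | 15-deoxy target | C=C1C(=O)O[C@@H]2/C=C(/C)C3=CC(=O)[C@](C)(C[C@@H](OC(=O)[C@H](C)CC)[C@@H]12)O3
A1 | alternative 1 | ω-formyl allylic bromide on the preformed furanone | O=C/C=C(/CO[Si](C)(C)C(C)(C)C)C1=CC(=O)[C@](C)(C[C@@H](OC(=O)[C@H](C)CC)/C=C(\CBr)C(=O)OC)O1
A2 | alternative 2 | 6-vinyl lactone / 5-alkenyl furanone diene | C=C1C(=O)O[C@H](C=C)[C@H]1[C@H](OC(=O)[C@H](C)CC)C[C@]1(C)OC(C(=C)CO[Si](C)(C)C(C)(C)C)=CC1=O
A3 | alternative 3 | 2,6-cis-dihydropyran diazoketone | C=C[C@H]1O[C@@H](CC(=O)C(C)=[N+]=[N-])C(CO[Si](C)(C)C(C)(C)C)=C[C@H]1O[Si](C)(C)C(C)(C)C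
A4 | alternative 3 | 11-oxabicyclo[6.2.1]undecadienone with C7=C8 | C[C@]12C/C=C\[C@H](O[Si](C)(C)C(C)(C)C)/C=C(/CO[Si](C)(C)C(C)(C)C)[C@H](CC1=O)O2
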